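**Retrosynthetic overview**

- Structural feature: in ring A (the 3,5-dihydroxy-2-prenylbenzoyl ring) the ketone-bearing C1 and the prenyl-bearing C2 are neighbours and C3/C5 carry the oxygens. This is the pattern of a cyclohexane-1,3-dione with carbon substituents on its α- and β-carbons.
- Ring A is therefore cut at C1–C2 (Michael) and C4–C5 (Dieckmann), leading back to ketone 1 and diester 2 by way of adduct 3 and dione 4. The ring is then aromatised through its bis-silyl dienol ether 5 to arene 6 and converted to Weinreb amide 7.
- The diaryl ketone C(=O)–C1' bond comes from aryllithium 10, made from phloroglucinol 8 through its tris-MOM ether 9, adding to 7 to give ketone 11.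
- The pyran ring is cut at O1–C2 and C4–C4a. After MOM removal (12) and silylation of the 4'-hydroxyl (13), 3-methylbut-2-enal 14 is annulated across C3' and the 2'-oxygen (through 15) to chromene 16, and fluoride releases target 17.
- Ring order: carbocyclic ring A (step 1), ring B brought in intact (step 5), pyran ring last (step 8).

Key step: step 1

Remark: the target has no stereocentre and no defined alkene geometry, so no stereocontrol is needed; 3, 4 and 5 are carried as isomer mixtures. Ring A is numbered from the ketone-bearing carbon (C1), with the prenyl group on C2; primed numbers refer to the phloroglucinol ring B.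

**Route**

Step 1
Reactants: 1 6-methylhept-5-en-2-one; 2 dimethyl maleate
Product: 4 methyl 2-(3-methylbut-2-enyl)-3,5-dioxocyclohexane-1-carboxylate (diastereomer mixture), via Michael adduct 3 (not isolated)
Conditions: NaOMe (1.5 equiv), MeOH, 0 °C to reflux; then cold aq. HCl to pH 2
Reagents that add atoms: none
Why: Methoxide equilibrates the enolates of 1, and the more substituted C3 enolate adds in a Michael reaction to the acceptor to give adduct 3, forming the ring A C1–C2 bond (any base-induced geometric isomerisation of the acceptor is inconsequential, since both geometries give the same adduct). The terminal methyl enolate of 3 then attacks the distal, CH2-bound ester in a Dieckmann condensation that forms C4–C5 and closes ring A in the 6-(enolendo)-exo-trig mode with loss of methoxide. Deprotonation of the resulting 1,3-dione, a vinylogous acid, removes the product from all the reversible steps and pulls the sequence forward; the closest known reaction type is the alkoxide-mediated Michael–Dieckmann condensation of acetone or acetonylsuccinates with maleate esters to 3,5-dioxocyclohexanecarboxylates. The two new stereocentres (C1 and C2) form without control, are both epimerisable and disappear once ring A becomes aromatic, so nothing needs to govern them. The selectivity required is addition at the CH2 and not the CH3 of 1, which the thermodynamically favoured substituted enolate under reversible protic conditions should secure; closure onto the proximal ester would need the disfavoured 5-(enolendo)-exo-trig mode and is reversible.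

Step 2
Reactants: 4 methyl 2-(3-methylbut-2-enyl)-3,5-dioxocyclohexane-1-carboxylate
Product: 6 methyl 2-(3-methylbut-2-enyl)-3,5-bis(triisopropylsilyloxy)benzoate, via bis-silyl dienol ether 5 (not isolated)
Conditions: TIPSOTf (2.3 equiv), Et3N (3 equiv), CH2Cl2, 0 °C to rt; hexane extraction and concentration; then DDQ (1.1 equiv), 2,4,6-collidine (2 equiv), toluene, 0 °C to rt
Reagents that add atoms: triisopropylsilyl trifluoromethanesulfonate (TIPSOTf), CC(C)[Si](C(C)C)(C(C)C)OS(=O)(=O)C(F)(F)F
Why: Soft enolisation with silyl triflate and amine should turn the enolised dione into the 1,3-bis(silyloxy)cyclohexa-1,3-diene 5 (its double-bond isomers converge), and DDQ dehydrogenation of this diene by hydride abstraction and proton loss should give the arene with both silyl ethers in place, under conditions free of acid and electrophilic halogen so that the prenyl alkene is left alone.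

Step 3
Reactants: 6 methyl 2-(3-methylbut-2-enyl)-3,5-bis(triisopropylsilyloxy)benzoate
Product: 7 N-methoxy-N-methyl-2-(3-methylbut-2-enyl)-3,5-bis(triisopropylsilyloxy)benzamide
Conditions: MeNH(OMe)·HCl (2 equiv), i-PrMgCl (4 equiv), THF, −20 °C to rt; aq. NH4Cl
Reagents that add atoms: N,O-dimethylhydroxylamine hydrochloride, CNOC.Cl
Why: Aminolysis of the methyl ester by the chloromagnesium amide of N,O-dimethylhydroxylamine (Weinreb amide formation) should proceed without hydroxide, which would strip the aryl silyl ethers, and leaves the alkene untouched.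

Step 4
Reactants: 8 phloroglucinol
Product: 9 1,3,5-tris(methoxymethoxy)benzene
Conditions: MOMCl (4 equiv), i-Pr2NEt (5 equiv), CH2Cl2/DMF, 0 °C to rt
Reagents that add atoms: chloromethyl methyl ether (MOMCl), COCCl
Why: The hard oxocarbenium-type electrophile should alkylate the three phenolic oxygens rather than carbon (Williamson-type acetal formation), giving a symmetrical substrate for directed metalation.

Step 5
Reactants: 9 1,3,5-tris(methoxymethoxy)benzene; 7 N-methoxy-N-methyl-2-(3-methylbut-2-enyl)-3,5-bis(triisopropylsilyloxy)benzamide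
Product: 11 [2-(3-methylbut-2-enyl)-3,5-bis(triisopropylsilyloxy)phenyl][2,4,6-tris(methoxymethoxy)phenyl]methanone, via aryllithium 10 (not isolated)
Conditions: 9 (1.4 equiv), n-BuLi (1.3 equiv), THF, 0 °C, 1 h; then 7 (1.0 equiv), −78 °C to 0 °C; aq. NH4Cl
Reagents that add atoms: none
Why: Directed ortho-metalation between two MOM ethers (all three ring positions are equivalent) gives 10, which should add once to the N-methoxy-N-methylamide in a Weinreb ketone synthesis, the ketone being released only on quench and being too hindered for a second addition, while the low temperature favours addition over deprotonation of the benzylic methylene.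

Step 6
Reactants: 11 [2-(3-methylbut-2-enyl)-3,5-bis(triisopropylsilyloxy)phenyl][2,4,6-tris(methoxymethoxy)phenyl]methanone
Product: 12 [2-(3-methylbut-2-enyl)-3,5-bis(triisopropylsilyloxy)phenyl](2,4,6-trihydroxyphenyl)methanone
Conditions: HCl (0.5 M in MeOH), THF, 40 °C
Reagents that add atoms: none
Why: Acid-catalysed acetal exchange with methanol should remove the three MOM groups, while the acid-robust aryl triisopropylsilyl ethers stay on and keep the oxygen next to the prenyl group blocked, so that no chroman can form on ring A.

Step 7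
Reactants: 12 [2-(3-methylbut-2-enyl)-3,5-bis(triisopropylsilyloxy)phenyl](2,4,6-trihydroxyphenyl)methanone
Product: 13 [2,6-dihydroxy-4-(triisopropylsilyloxy)phenyl][2-(3-methylbut-2-enyl)-3,5-bis(triisopropylsilyloxy)phenyl]methanone
Conditions: TIPSCl (1.05 equiv), imidazole (2.5 equiv), DMF, 0 °C
Reagents that add atoms: chlorotriisopropylsilane (TIPSCl), CC(C)[Si](Cl)(C(C)C)C(C)C
Why: Silylation with a bulky chlorosilane should pick the 4'-hydroxyl, which is the most acidic (para to the ketone) and the only unhindered one, the 2'- and 6'-hydroxyls being flanked by the aroyl group and tied up in hydrogen bonding to the ketone.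

Step 8
Reactants: 13 [2,6-dihydroxy-4-(triisopropylsilyloxy)phenyl][2-(3-methylbut-2-enyl)-3,5-bis(triisopropylsilyloxy)phenyl]methanone; 14 3-methylbut-2-enal
Product: 16 [7-hydroxy-2,2-dimethyl-5-(triisopropylsilyloxy)-2H-chromen-8-yl][2-(3-methylbut-2-enyl)-3,5-bis(triisopropylsilyloxy)phenyl]methanone, via ortho-quinone methide 15 (not isolated)
Conditions: 14 (1.5 equiv), ethylenediammonium diacetate (20 mol%), toluene, 110 °C
Reagents that add atoms: none
Why: Amine-catalysed Knoevenagel-type condensation of the enal at C3' and loss of water should give the ortho-quinone methide 15, whose oxa-6π electrocyclisation closes the 2,2-dimethylpyran; because the 4'-oxygen is silylated, only an ortho oxygen can close the ring, which fixes the 8-aroyl regiochemistry, and the two ortho hydroxyls are equivalent by symmetry.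

Step 9
Reactants: 16 [7-hydroxy-2,2-dimethyl-5-(triisopropylsilyloxy)-2H-chromen-8-yl][2-(3-methylbut-2-enyl)-3,5-bis(triisopropylsilyloxy)phenyl]methanone
Product: 17 [3,5-dihydroxy-2-(3-methylbut-2-enyl)phenyl](5,7-dihydroxy-2,2-dimethyl-2H-chromen-8-yl)methanone (target)
Conditions: Bu4NF (3.5 equiv), AcOH (3.5 equiv), THF, 0 °C; pH 7 phosphate buffer work-up
Reagents that add atoms: none
Why: Buffered fluoride should cleave all three aryl silyl ethers (fluoride-mediated desilylation) under near-neutral conditions, so that the chromene and the ortho-prenylphenol, both acid-sensitive, are not exposed to acid.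

**Compound list**

1 | 6-methylhept-5-en-2-one | CC(=O)CCC=C(C)C | starting material
2 | dimethyl maleate | COC(=O)/C=C\C(=O)OC | starting material
3 | dimethyl 2-(6-methyl-2-oxohept-5-en-3-yl)butanedioate (diastereomer mixture) | CC(=O)C(CC=C(C)C)C(CC(=O)OC)C(=O)OC | intermediate (not isolated)
4 | methyl 2-(3-methylbut-2-enyl)-3,5-dioxocyclohexane-1-carboxylate (diastereomer mixture, largely enolised) | COC(=O)C1CC(=O)CC(=O)C1CC=C(C)C | intermediate
5 | methyl 2-(3-methylbut-2-enyl)-3,5-bis(triisopropylsilyloxy)cyclohexa-3,5-diene-1-carboxylate (one of the convergent diene isomers) | COC(=O)C1C=C(O[Si](C(C)C)(C(C)C)C(C)C)C=C(O[Si](C(C)C)(C(C)C)C(C)C)C1CC=C(C)C | intermediate (not isolated)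
6 | methyl 2-(3-methylbut-2-enyl)-3,5-bis(triisopropylsilyloxy)benzoate | COC(=O)c1cc(O[Si](C(C)C)(C(C)C)C(C)C)cc(O[Si](C(C)C)(C(C)C)C(C)C)c1CC=C(C)C | intermediate
7 | N-methoxy-N-methyl-2-(3-methylbut-2-enyl)-3,5-bis(triisopropylsilyloxy)benzamide | CON(C)C(=O)c1cc(O[Si](C(C)C)(C(C)C)C(C)C)cc(O[Si](C(C)C)(C(C)C)C(C)C)c1CC=C(C)C | intermediate
8 | phloroglucinol (benzene-1,3,5-triol) | Oc1cc(O)cc(O)c1 | starting material
9 | 1,3,5-tris(methoxymethoxy)benzene | COCOc1cc(OCOC)cc(OCOC)c1 | intermediate
10 | 2,4,6-tris(methoxymethoxy)phenyllithium | [Li]c1c(OCOC)cc(OCOC)cc1OCOC | intermediate (not isolated)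
11 | [2-(3-methylbut-2-enyl)-3,5-bis(triisopropylsilyloxy)phenyl][2,4,6-tris(methoxymethoxy)phenyl]methanone | COCOc1cc(OCOC)c(C(=O)c2cc(O[Si](C(C)C)(C(C)C)C(C)C)cc(O[Si](C(C)C)(C(C)C)C(C)C)c2CC=C(C)C)c(OCOC)c1 | intermediate
12 | [2-(3-methylbut-2-enyl)-3,5-bis(triisopropylsilyloxy)phenyl](2,4,6-trihydroxyphenyl)methanone | CC(C)=CCc1c(O[Si](C(C)C)(C(C)C)C(C)C)cc(O[Si](C(C)C)(C(C)C)C(C)C)cc1C(=O)c1c(O)cc(O)cc1O | intermediate
13 | [2,6-dihydroxy-4-(triisopropylsilyloxy)phenyl][2-(3-methylbut-2-enyl)-3,5-bis(triisopropylsilyloxy)phenyl]methanone | CC(C)=CCc1c(O[Si](C(C)C)(C(C)C)C(C)C)cc(O[Si](C(C)C)(C(C)C)C(C)C)cc1C(=O)c1c(O)cc(O[Si](C(C)C)(C(C)C)C(C)C)cc1O | intermediate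
14 | 3-methylbut-2-enal | CC(C)=CC=O | starting material
15 | 3-hydroxy-6-(3-methylbut-2-enylidene)-2-[2-(3-methylbut-2-enyl)-3,5-bis(triisopropylsilyloxy)benzoyl]-5-(triisopropylsilyloxy)cyclohexa-2,4-dien-1-one (alkylidene geometry not defined) | CC(C)=CCc1c(O[Si](C(C)C)(C(C)C)C(C)C)cc(O[Si](C(C)C)(C(C)C)C(C)C)cc1C(=O)C1=C(O)C=C(O[Si](C(C)C)(C(C)C)C(C)C)C(=CC=C(C)C)C1=O | intermediate (not isolated)
16 | [7-hydroxy-2,2-dimethyl-5-(triisopropylsilyloxy)-2H-chromen-8-yl][2-(3-methylbut-2-enyl)-3,5-bis(triisopropylsilyloxy)phenyl]methanone | CC(C)=CCc1c(O[Si](C(C)C)(C(C)C)C(C)C)cc(O[Si](C(C)C)(C(C)C)C(C)C)cc1C(=O)c1c(O)cc(O[Si](C(C)C)(C(C)C)C(C)C)c2c1OC(C)(C)C=C2 | intermediate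
17 | [3,5-dihydroxy-2-(3-methylbut-2-enyl)phenyl](5,7-dihydroxy-2,2-dimethyl-2H-chromen-8-yl)methanone | CC(C)=CCc1c(O)cc(O)cc1C(=O)c1c(O)cc(O)c2c1OC(C)(C)C=C2 | target

**Step count**

Total: 9 steps. Longest linear sequence: 8 steps (steps 1, 2, 3, 5, 6, 7, 8, 9); the ring B branch contributes step 4.

**Steps most likely to fail**

Step 1. The conjugate addition may take place at the methyl carbon of 1, which after ring closure would place the prenyl group between the two carbonyls. Methoxide addition to the acceptor and self-condensation of the ketone may also drain the reactants before the ring closes. The fallback sets out from 2 and returns at 3, then 4. Methyl acetoacetate (CC(=O)CC(=O)OC) is added to 2 with catalytic NaOMe in MeOH to give trimethyl 4-oxopentane-1,2,3-tricarboxylate F1. The doubly activated methine of F1 is alkylated with 1-bromo-3-methylbut-2-ene (CC(C)=CCBr) and K2CO3 in acetone to give trimethyl 3-acetyl-6-methylhept-5-ene-1,2,3-tricarboxylate F2, which places the prenyl group and the succinate on the same carbon by construction. Krapcho demethoxycarbonylation of the β-keto ester (LiCl, wet DMSO, 140 °C) should then give 3 as a single regioisomer, and NaOMe in MeOH closes it to 4 as in step 1.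

Step 2. Bis-silylation may stop at the mono-silyl vinylogous ester, silyl groups may be lost during the oxidation, or DDQ may go on to abstract hydride from the benzylic and allylic methylene of the prenyl group once the arene has formed. The fallback sets out from 4 and returns at 6, replacing dehydrogenation by halogenation and elimination. The enolised dione is chlorinated at C4 with N-chlorosuccinimide (CH2Cl2, 0 °C) to methyl 4-chloro-2-(3-methylbut-2-enyl)-3,5-dioxocyclohexane-1-carboxylate F3. Heating F3 with LiCl and Li2CO3 in DMF at 100 °C should eliminate hydrogen chloride (halide shift to the α'-carbon or 1,4-elimination, then tautomerisation) to methyl 3,5-dihydroxy-2-(3-methylbut-2-enyl)benzoate F4, with the carbonate keeping the medium non-acidic for the ortho-prenylphenol. Silylation of F4 with TIPSCl and imidazole in DMF gives 6.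

Step 8. Carbon–carbon bond formation at C3' may be slow next to the bulky silyl ether, a second annulation may take place at the remaining hydroxyl, or loss of the 4'-silyl group at high temperature may open ring closure onto the para oxygen and erode the regiochemistry. The fallback sets out from 13 and returns at 16, replacing the intermolecular condensation by a sigmatropic route. One ortho hydroxyl of 13 is alkylated with 3-chloro-3-methylbut-1-yne (CC(C)(Cl)C#C), DBU and catalytic CuCl2 in MeCN at 0 °C to [2-hydroxy-6-(2-methylbut-3-yn-2-yloxy)-4-(triisopropylsilyloxy)phenyl][2-(3-methylbut-2-enyl)-3,5-bis(triisopropylsilyloxy)phenyl]methanone F5. Heating F5 in xylene at 140 °C should trigger the aromatic Claisen rearrangement to C3' (C1' is blocked), followed by a 1,5-hydrogen shift and oxa-6π ring closure to 16.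

**Further compounds**

F1 | step 1 | trimethyl 4-oxopentane-1,2,3-tricarboxylate | CC(=O)C(C(=O)OC)C(CC(=O)OC)C(=O)OC
F2 | step 1 | trimethyl 3-acetyl-6-methylhept-5-ene-1,2,3-tricarboxylate | CC(=O)C(CC=C(C)C)(C(=O)OC)C(CC(=O)OC)C(=O)OC
F3 | step 2 | methyl 4-chloro-2-(3-methylbut-2-enyl)-3,5-dioxocyclohexane-1-carboxylate | COC(=O)C1CC(=O)C(Cl)C(=O)C1CC=C(C)C
F4 | step 2 | methyl 3,5-dihydroxy-2-(3-methylbut-2-enyl)benzoate | COC(=O)c1cc(O)cc(O)c1CC=C(C)C
F5 | step 8 | [2-hydroxy-6-(2-methylbut-3-yn-2-yloxy)-4-(triisopropylsilyloxy)phenyl][2-(3-methylbut-2-enyl)-3,5-bis(triisopropylsilyloxy)phenyl]methanone | CC(C)=CCc1c(O[Si](C(C)C)(C(C)C)C(C)C)cc(O[Si](C(C)C)(C(C)C)C(C)C)cc1C(=O)c1c(O)cc(O[Si](C(C)C)(C(C)C)C(C)C)cc1OC(C)(C)C#C
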